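(The data are simulated for substances that don't exist; the scatter is artificial.)

In a closed flask the percentages of the starting material charged, counted over every form it stands in, add up to a constant, so target and other capture product together stay within 100 %.

common to all: starting material 0.50 M

| charge | first nucleophile | second nucleophile | remark | time |
|---|---|---|---|---|
| alder | 0.55 M | 1 M | run made earlier |  |
| oak | 0.55 M | 2.2 M | run made earlier |  |
| birch | 1.1 M | 1.5 M | run made earlier |  |
| flask | 0.550 M | 1.50 M |  | 3.0 d |

- alder (time / h: other capture product / %, target / %): 10.0: 6.3, 0; 20.0: 12.2, 0; 30.0: 15.9, 0; 40.0: 19.7, 0.5
- oak (time / h: other capture product / %, target / %): 5.00: 4.0, 2.1; 15.0: 11.2, 1.1; 30.0: 21.2, 0; 40.0: 25.1, 1.9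
- birch (time / h: other capture product / %, target / %): 10.0: 7.2, 0; 20.0: 11.6, 0; 30.0: 16.7, 1.3; 40.0: 23.2, 0.1

(readings scatter by 1 percentage point)

- ratio of other capture product to target at 2.5 h
- ratio of other capture product to target at 12 h
- ratio of other capture product to target at 3.0 d
- which of other capture product and target there is more of at 3.0 d

- the numbers in the tables scatter with a standard deviation of 1 percentage point

From the alder to the oak run the second nucleophile rises by a factor of 2.20, but the other capture product at 40.0 h rises by a factor of 1.27, less. So I take the concentration that sets the order to be c(starting material). The birch run has the flask's second nucleophile, and its first nucleophile is 1.1 M against the flask's 0.550 M. It reads 23.2 % at 40.0 h. From that reading I define the capture clock, the pseudo-first-order constant with which starting material appears as other capture product: 0.00660 h⁻¹. My reckoning for the flask is then 37.8 % of other capture product at 3.0 d.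

Turned round, the target leads the flask only if it passes that figure. The birch run's target reads 1.3 % and 0.1 % at its last two times, with a scatter of 1 point, so a target in the flask that stood at that last reading at 40.0 h would have to gain 38 points in the remaining 32.0 h. I therefore expect the other capture product to lead, and I set no ratio on a target this close to zero.

The forecast does set ratios: 300, 70 and 13 at 2.5 h, 12 h and 3.0 d, with other capture product ahead. In its words, “The ratios are therefore very large early and fall with time, with wide uncertainty.”

The flask gives ratios of 4.99, 23.2 and 188, with other capture product ahead.

    starting material → intermediate (k = 0.0110 h⁻¹)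
    first nucleophile + intermediate ⇌ target (K = 4.90 M⁻¹, k = 4.80 M⁻¹ h⁻¹)
    second nucleophile + intermediate → other capture product (k = 3.50 M⁻¹ h⁻¹)
    intermediate → solvolysis product (k = 2.40 h⁻¹)

The lead agrees with the forecast, but the ratio climbs with time where the forecast's falls. At 3.0 d the flask holds 36.6 % of other capture product against the clock's 37.8 %, and 0.194 % of target. A neighbouring flask with 2.2 M of first nucleophile, the rest unchanged, gets the same clock and so the same 37.8 %. It gives 36.2 % of other capture product, with 0.786 % of target and a ratio of 46.1 at the end.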